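1. The unit I used was the millimolar: in these flasks, one percentage point of product is 1.00 mM.

| flask | substrate | capture agent | free catalyst | remark |
|---|---|---|---|---|
| teal | 0.10 M | 0.030 M | 1.2 mM | run made earlier |
| violet | 0.10 M | 0.030 M | 1.9 mM | run made earlier |
| flask | 0.10 M | 0.0300 M | 2.5 mM |  |

| run | time / h | product / % |
|---|---|---|
| teal | 2.00 | 2.9 |
| teal | 4.00 | 7.8 |
| teal | 5.00 | 8.5 |
| teal | 8.00 | 13.3 |
| violet | 0.833 | 2.9 |
| violet | 2.50 | 7.9 |
| violet | 5.00 | 14.8 |
| violet | 8.00 | 19.8 |

(scatter of a reading: 1 percentage point)



1. factor on the rate of making product when 20% of the substrate are converted if free catalyst is charged twice over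
2. factor on the rate when 20% of the substrate are converted if free catalyst is charged at 25 mM instead

2. The bench rule says that rate goes with the catalyst charged, so charging twice over gives a factor of 2, and 25 mM gives 10.0. Near 7.9% product, teal took 1.60 times as long as violet, against a charge ratio of 1.58. Near 2.9%, though, the same time ratio read 2.40, so the check is rough.

3. Violet's late slope, between 5.00 h and 8.00 h, was 0.527 of its early slope, at a mean product of 17.3%. I charged the whole fall to lost catalyst, though substrate fell too. A straight fall then reaches zero at 36.6% product, which gives a reading of the turnover number, N = 19.3, with the scatter of the violet readings in it. N is the rate of making product divided by the rate of losing catalyst, or product made per catalyst lost. Time drops out of that ratio.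

4. Taking 20% conversion as that much product, I reckoned a loss of about 1.04 mM of catalyst in this flask, which is 41.5% of its charge. The bench rule holds while that share is small, so at this charge I did not trust it. At equal conversion I took the rate to go with charge minus loss, which gave my own factors of 2.71 and 16.4.

5. The forecast differed from mine, at 2.3 and 14, and said “the data cannot separate the possible causes”.

6. The simulation gave 2.62 and 15.0.

    substrate + free catalyst ⇌ catalyst intermediate (K = 150 M⁻¹, k = 40.0 M⁻¹ h⁻¹)
    catalyst intermediate → free catalyst + product (k = 5.00 h⁻¹)
    catalyst intermediate + capture agent → trapped intermediate (k = 6.00 M⁻¹ h⁻¹)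
    substrate + catalyst intermediate → spent catalyst (k = 0.820 M⁻¹ h⁻¹)

At 12.0 h, this flask held trapped intermediate at 47.0% and spent catalyst at 17.8% of the catalyst charged, against product at 33.3% of the substrate, so N read 20.5. By my N, the same 1.04 mM is 4.16% of a 25 mM charge, and the factor of 15.0 for that charge stands above the bench 10.0. Trapping by capture agent is a proven part of the loss: this flask, with that step taken away, made product at 20% conversion at 1.43 times its actual rate.

The readings come from a simulation with constants of no real substance; the scatter is artificial.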